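I was to read this flask at 6.0 min.

electrophile 0.080 M; nucleophile 0.160 M; buffer base 0.160 M; buffer acid 0.0240 M; time 6.0 min

    electrophile + nucleophile → acid + product + leaving group (k1 = 0.75 M⁻¹ min⁻¹)
    protonated nucleophile ⇌ nucleophile + acid, settled at all times (K2 = 6.3 × 10⁻¹⁰ M)
    buffer acid ⇌ buffer base + acid, settled at all times (K3 = 4.0 × 10⁻⁹ M)
    2 nucleophile → homo dimer (k4 = 2.1 M⁻¹ min⁻¹)
    electrophile + product ⇌ idle adduct, settled at all times (K5 = 170 M⁻¹)

- acid is the free proton; pH is minus the decimal logarithm of its molar concentration
- percentages count the electrophile that a species holds: one idle adduct counts as two
- product is meant together with its idle adduct
- where a step has two of a species, its rate is k times that concentration squared, and two are used at each turn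
- in an amount of product, one idle adduct counts as one product
- what has gone from electrophile into another species counts as reacted, even if it can come back
- run time (flask): 6.0 min

- part of the electrophile that has reacted at 6.0 min
- pH of the solution at 6.0 min

**Main step.** With the nucleophile held at its charge, a pseudo-first-order picture, step 1 alone gave the electrophile a half-life of 5.8 min, so I reckoned 51.3% reacted at the reading.

**Proton shift.** The buffer acid's constant, 4.0 × 10⁻⁹ M, stands above the protonated nucleophile's, 6.3 × 10⁻¹⁰ M, so as an estimate I passed the whole of the buffer acid to the nucleophile. That left 0.850 of its charge free, and the figure fell to 45.8%.

**Dimer step.** Just after the start, the dimer step used nucleophile 9.8 times as fast as the main step, so I let it set the second-order decay of the free nucleophile. The main-step constant times the time integral of that decay gave an exposure of 0.266, and the reacted part dropped to 23.3%.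

**Idle adduct.** Product binds free electrophile with the balance ratio g, the constant K5 times free electrophile, which began at 14. A share g/(1+g) of the product is therefore bound, and each bound product holds a second electrophile. The electrophile gone per product formed came to 1.93 at the charge: this is the electrophile cost, one plus the bound share. Multiplying the exposure by it gave 40.1%.

**Second round.** I put that answer back: the free electrophile it left lowered the cost to 1.89, and the reacted part became 39.5%. I had not charged the nucleophile for the main step's own use, so I thought this leaned high. I reckoned no pH.

**The result.** The forecast gave 38% (34% to 42%), lower than mine, and pH 9.33 (9.2 to 9.45), holding that “most of that is tied up as adduct, each holding two electrophiles”. The flask gave 37.6% reacted and pH 9.33, which put my figure 1.9 percentage points too high.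

**Cost reused.** At 6.00 min this flask held 62.4% of its electrophile free, so the cost stood at 1.89, against my 1.89. Product, idle adduct counted, stood at 19.8% of the charge, below the 20.9% that my reckoning implied. I took the neighbour flask, charged with 0.040 M of nucleophile and otherwise the same, through the same reckoning. With the whole of the buffer acid passed over, its exposure came to 0.0605, the second round put its cost at 1.92, and I got 11.0% reacted. The neighbour flask's simulated answer at 6.00 min was 15.2%, 4.2 points above that reckoning.

The constants used here are made up; the flask was simulated.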